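**Retrosynthetic overview**

1. Numbering used below: ring carbons C1 (the stereocentre) to C14, running through the ester-bearing alkene C3=C4, then C7=C8 and C11=C12; C15=C16 is the exocyclic methylene on C1.
2. Target 25 ← methyl ester 24 (saponification); 24 ← acyclic, achiral chloro-polyene 21 by the only ring-forming event: one-pot 9-BBN hydroboration and copper-catalysed enantioselective intramolecular SN2′ allyl–alkyl coupling, which forms C1–C14, closes the 14-membered carbocycle (the only ring), sets the only stereocentre and unveils the C15=C16 methylene.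
3. Enabling feature: C1 is the allylic carbon of the 1,1-disubstituted exocyclic alkene C15=C16, i.e. the γ-carbon of a 2-substituted allyl unit C16–C15=C1 that can carry a leaving group on C16; C14 is the end of the C13–C14 ethylene arm on the ring-alkene carbon C12, i.e. the hydroboration product of a C11=C12–C13=C14 diene whose vinyl group is the only monosubstituted alkene in the precursor.
4. 21 ← aldehyde 18 (C1–C3, C15, C16, side chain) + phosphonate 9 (C4–C14) by Z-selective Still–Gennari olefination (C3=C4).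
5. 9 ← pent-4-ynal (Stork–Zhao iodo-olefination, carboalumination/oxirane opening, Stille vinylation, iodination, phosphonoacetate alkylation); 18 ← propargyl alcohol + homoprenyl bromide (anti-carbomagnesiation/iodination, THP protection, alkenyllithium/oxirane opening, oxidation).

Key step: step 13

Assumption: one enantiomer of the copper/DTBM-SEGPHOS catalyst is taken to deliver the (R)-configured ring carbon on this β-substituted (Z)-allylic chloride; the first run shows which, and the route is written for that enantiomer.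

**Route**

Step 1
Reactants: 1 pent-4-ynal
Product: 2 (5Z)-6-iodohept-5-en-1-yne
Conditions: EtPPh3I, n-BuLi, THF, 0 °C to rt; I2, −78 °C; NaN(SiMe3)2, −20 °C; then 1, −78 to −20 °C
Reagents that add atoms: ethyltriphenylphosphonium iodide, CC[P+](c1ccccc1)(c1ccccc1)c1ccccc1.[I-]; iodine, II
Why: Stork–Zhao-type Wittig olefination: the α-iodoethylidene ylide adds to the unhindered aldehyde under kinetic control to give the (Z)-2-iodoalkene (iodine cis to the chain), and the ylide is too weak a base to remove the alkyne C–H.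

Step 2
Reactants: 2 (5Z)-6-iodohept-5-en-1-yne
Product: 5 (3E,7Z)-8-iodo-4-methylnona-3,7-dien-1-ol, via alkenyldimethylalane 3 (not isolated), via lithium alkenylalanate 4 (not isolated)
Conditions: Me3Al (2 equiv), Cp2ZrCl2 (0.25 equiv), CH2Cl2, 0 °C to rt; evaporate, hexane; n-BuLi (1 equiv), THF, −78 °C; ethylene oxide, −78 to 0 °C; H2O
Reagents that add atoms: trimethylaluminium, C[Al](C)C; ethylene oxide, C1CO1
Why: Zirconium-catalysed methylalumination (Negishi carboalumination) adds Me and Al syn across the terminal alkyne with Me on the internal carbon, and the derived lithium alanate transfers the alkenyl group to ethylene oxide with retention, fixing the E-trisubstituted alkene; the vinyl iodide is inert to Me3Al, and ate-complex formation with n-BuLi at −78 °C is far faster than iodine–lithium exchange.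

Step 3
Reactants: 5 (3E,7Z)-8-iodo-4-methylnona-3,7-dien-1-ol
Product: 6 (3E,7Z)-4,8-dimethyldeca-3,7,9-trien-1-ol
Conditions: CH2=CHSnBu3, Pd2(dba)3 (2.5 mol%), AsPh3 (20 mol%), DMF, rt
Reagents that add atoms: tributyl(vinyl)stannane, C=C[Sn](CCCC)(CCCC)CCCC
Why: Stille coupling with retention of the Z-alkenyl iodide geometry; ligand-accelerated transmetalation at room temperature should outrun Heck-type cyclisation onto the remote trisubstituted alkene, and the free alcohol is tolerated.

Step 4
Reactants: 6 (3E,7Z)-4,8-dimethyldeca-3,7,9-trien-1-ol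
Product: 7 (3Z,7E)-10-iodo-3,7-dimethyldeca-1,3,7-triene
Conditions: I2, PPh3, imidazole, CH2Cl2, 0 °C to rt
Reagents that add atoms: iodine, II
Why: Appel-type iodination of the unhindered primary alcohol by SN2 displacement of the alkoxyphosphonium ion, with no effect on the alkenes.

Step 5
Reactants: 7 (3Z,7E)-10-iodo-3,7-dimethyldeca-1,3,7-triene, 8 methyl 2-[bis(2,2,2-trifluoroethoxy)phosphoryl]acetate
Product: 9 methyl (5E,9Z)-2-[bis(2,2,2-trifluoroethoxy)phosphoryl]-6,10-dimethyldodeca-5,9,11-trienoate (racemic at C2)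
Conditions: 8 (1.5 equiv), NaH, DMF, 0 °C; then 7, 50 °C
Reagents that add atoms: none
Why: SN2 C-alkylation of the sodium salt of the Still–Gennari phosphonoacetate by the primary iodide; the excess of 8 suppresses dialkylation.

Step 6
Reactants: 10 prop-2-yn-1-ol, 11 5-bromo-2-methylpent-2-ene
Product: 14 (2Z)-3-iodo-2-(4-methylpent-3-en-1-yl)prop-2-en-1-ol, via homoprenylmagnesium bromide 12 (not isolated), via chelated alkenylmagnesium alkoxide 13 (not isolated)
Conditions: 11, Mg, THF; 10, CuI (10 mol%), THF, −10 °C to rt; I2, −78 to 0 °C; aq. NH4Cl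
Reagents that add atoms: iodine, II
Why: Copper-catalysed, hydroxyl-directed anti-carbomagnesiation of the propargylic alcohol puts the alkyl group on the internal carbon and magnesium in a five-membered chelate cis to CH2O, and iodinolysis with retention gives the (Z)-iodide.

Step 7
Reactants: 14 (2Z)-3-iodo-2-(4-methylpent-3-en-1-yl)prop-2-en-1-ol
Product: 15 2-{[(2Z)-3-iodo-2-(4-methylpent-3-en-1-yl)prop-2-en-1-yl]oxy}oxane (racemic at the acetal carbon)
Conditions: 3,4-dihydro-2H-pyran, PPTS (cat.), CH2Cl2, rt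
Reagents that add atoms: 3,4-dihydro-2H-pyran, C1=COCCC1
Why: Acid-catalysed acetalisation of the alcohol with dihydropyran; an acetal is preferred to a silyl ether because a silyl group cis to the alkenyllithium of step 8 could migrate from O to C.

Step 8
Reactants: 15 2-{[(2Z)-3-iodo-2-(4-methylpent-3-en-1-yl)prop-2-en-1-yl]oxy}oxane
Product: 17 (3Z)-8-methyl-4-[(oxan-2-yloxy)methyl]nona-3,7-dien-1-ol, via alkenyllithium 16 (not isolated)
Conditions: t-BuLi (2.1 equiv), Et2O, −78 °C; ethylene oxide, −78 °C to rt; H2O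
Reagents that add atoms: ethylene oxide, C1CO1
Why: Iodine–lithium exchange with retention gives a configurationally stable, chelated alkenyllithium that opens ethylene oxide (SN2) to the homoallylic alcohol.

Step 9
Reactants: 17 (3Z)-8-methyl-4-[(oxan-2-yloxy)methyl]nona-3,7-dien-1-ol
Product: 18 (3Z)-8-methyl-4-[(oxan-2-yloxy)methyl]nona-3,7-dienal (used at once, no chromatography)
Conditions: Dess–Martin periodinane, pyridine, CH2Cl2, 0 °C
Reagents that add atoms: none
Why: Dess–Martin oxidation under buffered, non-basic conditions gives the β,γ-unsaturated aldehyde without migration of the alkene into conjugation.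

Step 10
Reactants: 18 (3Z)-8-methyl-4-[(oxan-2-yloxy)methyl]nona-3,7-dienal, 9 methyl (5E,9Z)-2-[bis(2,2,2-trifluoroethoxy)phosphoryl]-6,10-dimethyldodeca-5,9,11-trienoate
Product: 19 methyl (2Z,5Z)-2-[(3E,7Z)-4,8-dimethyldeca-3,7,9-trien-1-yl]-10-methyl-6-[(oxan-2-yloxy)methyl]undeca-2,5,9-trienoate
Conditions: 9, KN(SiMe3)2, 18-crown-6, THF, −78 °C; then 18, −78 °C
Reagents that add atoms: none
Why: Still–Gennari variant of the Horner–Wadsworth–Emmons reaction: the electron-poor bis(trifluoroethyl) phosphonate eliminates fast from the kinetically formed adduct, so the aldehyde-derived carbon ends up cis to CO2Me ((Z)-trisubstituted enoate), and the pre-formed potassium phosphonate adds at −78 °C faster than it enolises the aldehyde.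

Step 11
Reactants: 19 methyl (2Z,5Z)-2-[(3E,7Z)-4,8-dimethyldeca-3,7,9-trien-1-yl]-10-methyl-6-[(oxan-2-yloxy)methyl]undeca-2,5,9-trienoate
Product: 20 methyl (2Z,5Z)-2-[(3E,7Z)-4,8-dimethyldeca-3,7,9-trien-1-yl]-6-(hydroxymethyl)-10-methylundeca-2,5,9-trienoate
Conditions: PPTS (cat.), MeOH, 40 °C
Reagents that add atoms: none
Why: Acid-catalysed transacetalisation to methanol frees the primary allylic alcohol without touching the ester, the skipped diene or the conjugated diene.

Step 12
Reactants: 20 methyl (2Z,5Z)-2-[(3E,7Z)-4,8-dimethyldeca-3,7,9-trien-1-yl]-6-(hydroxymethyl)-10-methylundeca-2,5,9-trienoate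
Product: 21 methyl (2Z,5Z)-6-(chloromethyl)-2-[(3E,7Z)-4,8-dimethyldeca-3,7,9-trien-1-yl]-10-methylundeca-2,5,9-trienoate
Conditions: PPh3, Cl3CC(O)CCl3, CH2Cl2, −20 to 0 °C
Reagents that add atoms: hexachloroacetone, ClC(Cl)(Cl)C(=O)C(Cl)(Cl)Cl
Why: Appel-type chlorination: chloride displaces the alkoxyphosphonium ion at the primary carbon (SN2) under neutral conditions, without allylic transposition or alkene isomerisation.

Step 13
Reactants: 21 methyl (2Z,5Z)-6-(chloromethyl)-2-[(3E,7Z)-4,8-dimethyldeca-3,7,9-trien-1-yl]-10-methylundeca-2,5,9-trienoate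
Product: 24 methyl (1Z,4R,7Z,11E)-7,11-dimethyl-4-(6-methylhepta-1,5-dien-2-yl)cyclotetradeca-1,7,11-triene-1-carboxylate, via B-alkyl-9-BBN borane 22 (not isolated), via potassium methoxyborate 23 (not isolated)
Conditions: 9-BBN dimer (0.55 equiv), THF, rt; KOMe (1.1 equiv), 0 °C; syringe-pump addition over 12 h to (CuOTf)2·toluene (10 mol% Cu), DTBM-SEGPHOS (12 mol%, enantiomer chosen for the drawn configuration of 24), 1,4-dioxane/CH2Cl2, 15 °C, 2 mM final
Reagents that add atoms: none
Why: Proposed new method: 9-BBN adds to the terminal CH=CH2 of the 1,3-diene (the only monosubstituted alkene; every other alkene is trisubstituted) to give the homoallylic borane 22, which as its methoxyborate 23 transfers the primary alkyl group to phosphine-bound monovalent copper; the alkylcopper then attacks the γ-carbon (C1) of the 2-substituted allylic chloride in a formal SN2′ process (addition across C1=C15 and β-elimination of chloride, or anti oxidative addition to trivalent copper and reductive elimination), forming C1–C14 and releasing the C15=C16 methylene. The closest known reactions are the intermolecular copper/bisphosphine-catalysed enantioselective γ-selective coupling of (Z)-allylic chlorides with alkyl-9-BBN reagents and the copper-catalysed asymmetric SN2′ alkylation of β-substituted allylic chlorides with Grignard reagents; new here are the intramolecular, macrocyclising mode and the fully substituted β-carbon. The 14-membered carbocycle closes in a 14-exo-trig SN2′ mode (attacked carbon inside the ring, departing C=CH2 outside). The single stereocentre is set by catalyst control: the C2-symmetric bisphosphine on copper differentiates the enantiotopic faces of the geometrically pure (Z)-allylic chloride. The step needs γ- over α-attack (inherent to the copper/borate system), ring closure over oligomerisation (slow addition at high dilution to a chain pre-bent by three trisubstituted alkenes), and no base-induced 1,4-loss of HCl through the doubly allylic C2 methylene (methoxide is bound as the borate).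

Step 14
Reactants: 24 methyl (1Z,4R,7Z,11E)-7,11-dimethyl-4-(6-methylhepta-1,5-dien-2-yl)cyclotetradeca-1,7,11-triene-1-carboxylate
Product: 25 (1Z,4R,7Z,11E)-7,11-dimethyl-4-(6-methylhepta-1,5-dien-2-yl)cyclotetradeca-1,7,11-triene-1-carboxylic acid
Conditions: LiOH, THF/MeOH/H2O (3:1:1), 45 °C; then 1 M HCl
Reagents that add atoms: lithium hydroxide, [Li+].[OH-] (supplies the carboxyl OH oxygen)
Why: Saponification (acyl–oxygen cleavage) of the methyl ester; the stereocentre is not enolisable and hydroxide does not change the enoate geometry at this temperature.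

**Compound list**

1 | pent-4-ynal | C#CCCC=O | starting material
2 | (5Z)-6-iodohept-5-en-1-yne | C#CCC/C=C(/C)I | intermediate
3 | [(1E,5Z)-6-iodo-2-methylhepta-1,5-dien-1-yl]dimethylalumane | C[Al](C)/C=C(\C)CC/C=C(/C)I | intermediate
4 | lithium butyl[(1E,5Z)-6-iodo-2-methylhepta-1,5-dien-1-yl]dimethylaluminate | [Li+].CCCC[Al-](C)(C)/C=C(\C)CC/C=C(/C)I | intermediate
5 | (3E,7Z)-8-iodo-4-methylnona-3,7-dien-1-ol | OCC/C=C(\C)CC/C=C(/C)I | intermediate
6 | (3E,7Z)-4,8-dimethyldeca-3,7,9-trien-1-ol | OCC/C=C(\C)CC/C=C(/C)C=C | intermediate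
7 | (3Z,7E)-10-iodo-3,7-dimethyldeca-1,3,7-triene | ICC/C=C(\C)CC/C=C(/C)C=C | intermediate
8 | methyl 2-[bis(2,2,2-trifluoroethoxy)phosphoryl]acetate | COC(=O)CP(=O)(OCC(F)(F)F)OCC(F)(F)F | starting material
9 | methyl (5E,9Z)-2-[bis(2,2,2-trifluoroethoxy)phosphoryl]-6,10-dimethyldodeca-5,9,11-trienoate | COC(=O)C(CC/C=C(\C)CC/C=C(/C)C=C)P(=O)(OCC(F)(F)F)OCC(F)(F)F | intermediate
10 | prop-2-yn-1-ol | OCC#C | starting material
11 | 5-bromo-2-methylpent-2-ene | CC(C)=CCCBr | starting material
12 | (4-methylpent-3-en-1-yl)magnesium bromide | CC(C)=CCC[Mg]Br | intermediate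
13 | bromomagnesium (2Z)-3-(bromomagnesio)-2-(4-methylpent-3-en-1-yl)prop-2-en-1-olate | Br[Mg]/C=C(\CO[Mg]Br)CCC=C(C)C | intermediate
14 | (2Z)-3-iodo-2-(4-methylpent-3-en-1-yl)prop-2-en-1-ol | I/C=C(\CO)CCC=C(C)C | intermediate
15 | 2-{[(2Z)-3-iodo-2-(4-methylpent-3-en-1-yl)prop-2-en-1-yl]oxy}oxane | I/C=C(\COC1CCCCO1)CCC=C(C)C | intermediate
16 | {(1Z)-6-methyl-2-[(oxan-2-yloxy)methyl]hepta-1,5-dien-1-yl}lithium | [Li]/C=C(\COC1CCCCO1)CCC=C(C)C | intermediate
17 | (3Z)-8-methyl-4-[(oxan-2-yloxy)methyl]nona-3,7-dien-1-ol | OCC/C=C(\COC1CCCCO1)CCC=C(C)C | intermediate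
18 | (3Z)-8-methyl-4-[(oxan-2-yloxy)methyl]nona-3,7-dienal | O=CC/C=C(\COC1CCCCO1)CCC=C(C)C | intermediate
19 | methyl (2Z,5Z)-2-[(3E,7Z)-4,8-dimethyldeca-3,7,9-trien-1-yl]-10-methyl-6-[(oxan-2-yloxy)methyl]undeca-2,5,9-trienoate | CC(C)=CCC/C(COC1CCCCO1)=C/C/C=C(\C(=O)OC)CC/C=C(\C)CC/C=C(/C)C=C | intermediate
20 | methyl (2Z,5Z)-2-[(3E,7Z)-4,8-dimethyldeca-3,7,9-trien-1-yl]-6-(hydroxymethyl)-10-methylundeca-2,5,9-trienoate | CC(C)=CCC/C(CO)=C/C/C=C(\C(=O)OC)CC/C=C(\C)CC/C=C(/C)C=C | intermediate
21 | methyl (2Z,5Z)-6-(chloromethyl)-2-[(3E,7Z)-4,8-dimethyldeca-3,7,9-trien-1-yl]-10-methylundeca-2,5,9-trienoate | CC(C)=CCC/C(CCl)=C/C/C=C(\C(=O)OC)CC/C=C(\C)CC/C=C(/C)C=C | intermediate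
22 | methyl (2Z,5Z)-2-[(3E,7Z)-10-(9-borabicyclo[3.3.1]nonan-9-yl)-4,8-dimethyldeca-3,7-dien-1-yl]-6-(chloromethyl)-10-methylundeca-2,5,9-trienoate | CC(C)=CCC/C(CCl)=C/C/C=C(\C(=O)OC)CC/C=C(\C)CC/C=C(/C)CCB1C2CCCC1CCC2 | intermediate
23 | potassium methoxyborate of 22 (9-alkyl-9-methoxy-9-boranuidabicyclo[3.3.1]nonane, potassium salt) | CC(C)=CCC/C(CCl)=C/C/C=C(\C(=O)OC)CC/C=C(\C)CC/C=C(/C)CC[B-]1(OC)C2CCCC1CCC2.[K+] | intermediate
24 | methyl (1Z,4R,7Z,11E)-7,11-dimethyl-4-(6-methylhepta-1,5-dien-2-yl)cyclotetradeca-1,7,11-triene-1-carboxylate | C=C(CCC=C(C)C)[C@H]1C/C=C(\C(=O)OC)CC/C=C(\C)CC/C=C(/C)CC1 | intermediate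
25 | (1Z,4R,7Z,11E)-7,11-dimethyl-4-(6-methylhepta-1,5-dien-2-yl)cyclotetradeca-1,7,11-triene-1-carboxylic acid | C=C(CCC=C(C)C)[C@H]1C/C=C(\C(=O)O)CC/C=C(\C)CC/C=C(/C)CC1 | target

**Step count and risks**

Total step count: 14. Longest linear sequence: 10 steps (steps 1–5, then 10–14).

Steps most likely to fail:

Step 13 (Proposed new method). Oligomerisation may compete with ring closure, alkyl transfer to a γ-carbon next to a fully substituted β-carbon may be slow, enantiofacial discrimination may be weaker than on simpler allylic chlorides, and base may trigger 1,4-dehydrochlorination through the doubly allylic methylene. The fallback uses known chemistry, forms the same ring bond, sets out from 21 and comes back at 24. Hydroboration of 21 with 9-BBN (via 22) and oxidation with NaBO3·4H2O would give the primary alcohol methyl (2Z,5Z)-6-(chloromethyl)-2-[(3E,7Z)-10-hydroxy-4,8-dimethyldeca-3,7-dien-1-yl]-10-methylundeca-2,5,9-trienoate F1. Dess–Martin oxidation would give the aldehyde methyl (2Z,5Z)-6-(chloromethyl)-2-[(3E,7Z)-4,8-dimethyl-10-oxodeca-3,7-dien-1-yl]-10-methylundeca-2,5,9-trienoate F2. An intramolecular Nozaki–Hiyama–Kishi allylation (CrCl2, chiral oxazoline–sulfonamide ligand, Et3N, THF, high dilution) would close the 14-membered ring by γ-attack of the allylchromium on the aldehyde, the ligand enantiomer being chosen for the (R)-ring carbon, to give the homoallylic alcohol methyl (1Z,4R,5S,7Z,11E)-5-hydroxy-7,11-dimethyl-4-(6-methylhepta-1,5-dien-2-yl)cyclotetradeca-1,7,11-triene-1-carboxylate F3 (anti expected; the carbinol configuration is immaterial). Thiocarbonyldiimidazole/DMAP would give the thiocarbonyl imidazolide methyl (1Z,4R,5S,7Z,11E)-5-[(1H-imidazole-1-carbothioyl)oxy]-7,11-dimethyl-4-(6-methylhepta-1,5-dien-2-yl)cyclotetradeca-1,7,11-triene-1-carboxylate F4, and Barton–McCombie deoxygenation (Bu3SnH at high concentration, AIBN, toluene, 90 °C) would return 24.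

Step 10. The β,γ-unsaturated aldehyde may enolise and slip into conjugation before it is olefinated, and Z-selectivity may erode with the long α-substituent. The fallback makes the enoate from a robust aldehyde and forms C1–C2 by cross-coupling; it sets out from 9 and 15 and comes back at 19. Still–Gennari olefination of 9 with (tert-butyldimethylsilyloxy)acetaldehyde would give methyl (2Z,5E,9Z)-2-{2-[(tert-butyldimethylsilyl)oxy]ethylidene}-6,10-dimethyldodeca-5,9,11-trienoate F5. Ph3PBr2 would convert the silyl ether directly into the allylic bromide methyl (2Z,5E,9Z)-2-(2-bromoethylidene)-6,10-dimethyldodeca-5,9,11-trienoate F6. Iodide 15 would be lithiated as in step 8 (via 16) and quenched with Bu3SnCl to give tributyl{(1Z)-6-methyl-2-[(oxan-2-yloxy)methyl]hepta-1,5-dien-1-yl}stannane F7. A Stille allyl–alkenyl coupling of F6 with F7 (Pd2(dba)3, AsPh3, THF, rt) would give 19.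

Step 2. Iodine–lithium exchange at the alkenyl iodide may compete with ate-complex formation, and transfer of the alkenyl group to the oxirane may be incomplete. The fallback builds the diene by carbonyl olefination before the carboalumination, so no alkenyl iodide meets an alkyllithium; it sets out from 1 and comes back at 6. Still–Gennari olefination of 1 with methyl 2-[bis(2,2,2-trifluoroethoxy)phosphoryl]propanoate would give methyl (2Z)-2-methylhept-2-en-6-ynoate F8. DIBAL-H would give (2Z)-2-methylhept-2-en-6-yn-1-ol F9, and Dess–Martin oxidation would give (2Z)-2-methylhept-2-en-6-ynal F10. Wittig methylenation (Ph3P=CH2, THF, 0 °C) would give (3Z)-3-methylocta-1,3-dien-7-yne F11. Methylalumination (Me3Al, Cp2ZrCl2) would give [(1E,5Z)-2,6-dimethylocta-1,5,7-trien-1-yl]dimethylalumane F12, n-BuLi would give lithium butyl[(1E,5Z)-2,6-dimethylocta-1,5,7-trien-1-yl]dimethylaluminate F13, and ethylene oxide would give 6.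

Further compounds

F1 | step 13 | methyl (2Z,5Z)-6-(chloromethyl)-2-[(3E,7Z)-10-hydroxy-4,8-dimethyldeca-3,7-dien-1-yl]-10-methylundeca-2,5,9-trienoate | CC(C)=CCC/C(CCl)=C/C/C=C(\C(=O)OC)CC/C=C(\C)CC/C=C(/C)CCO
F2 | step 13 | methyl (2Z,5Z)-6-(chloromethyl)-2-[(3E,7Z)-4,8-dimethyl-10-oxodeca-3,7-dien-1-yl]-10-methylundeca-2,5,9-trienoate | CC(C)=CCC/C(CCl)=C/C/C=C(\C(=O)OC)CC/C=C(\C)CC/C=C(/C)CC=O
F3 | step 13 | methyl (1Z,4R,5S,7Z,11E)-5-hydroxy-7,11-dimethyl-4-(6-methylhepta-1,5-dien-2-yl)cyclotetradeca-1,7,11-triene-1-carboxylate | C=C(CCC=C(C)C)[C@H]1C/C=C(\C(=O)OC)CC/C=C(\C)CC/C=C(/C)C[C@@H]1O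
F4 | step 13 | methyl (1Z,4R,5S,7Z,11E)-5-[(1H-imidazole-1-carbothioyl)oxy]-7,11-dimethyl-4-(6-methylhepta-1,5-dien-2-yl)cyclotetradeca-1,7,11-triene-1-carboxylate | C=C(CCC=C(C)C)[C@H]1C/C=C(\C(=O)OC)CC/C=C(\C)CC/C=C(/C)C[C@@H]1OC(=S)n1ccnc1
F5 | step 10 | methyl (2Z,5E,9Z)-2-{2-[(tert-butyldimethylsilyl)oxy]ethylidene}-6,10-dimethyldodeca-5,9,11-trienoate | CC(C)(C)[Si](C)(C)OC/C=C(\C(=O)OC)CC/C=C(\C)CC/C=C(/C)C=C
F6 | step 10 | methyl (2Z,5E,9Z)-2-(2-bromoethylidene)-6,10-dimethyldodeca-5,9,11-trienoate | BrC/C=C(\C(=O)OC)CC/C=C(\C)CC/C=C(/C)C=C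
F7 | step 10 | tributyl{(1Z)-6-methyl-2-[(oxan-2-yloxy)methyl]hepta-1,5-dien-1-yl}stannane | CCCC[Sn](CCCC)(CCCC)/C=C(\COC1CCCCO1)CCC=C(C)C
F8 | step 2 | methyl (2Z)-2-methylhept-2-en-6-ynoate | C#CCC/C=C(/C)C(=O)OC
F9 | step 2 | (2Z)-2-methylhept-2-en-6-yn-1-ol | C#CCC/C=C(/C)CO
F10 | step 2 | (2Z)-2-methylhept-2-en-6-ynal | C#CCC/C=C(/C)C=O
F11 | step 2 | (3Z)-3-methylocta-1,3-dien-7-yne | C#CCC/C=C(/C)C=C
F12 | step 2 | [(1E,5Z)-2,6-dimethylocta-1,5,7-trien-1-yl]dimethylalumane | C[Al](C)/C=C(\C)CC/C=C(/C)C=C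
F13 | step 2 | lithium butyl[(1E,5Z)-2,6-dimethylocta-1,5,7-trien-1-yl]dimethylaluminate | [Li+].CCCC[Al-](C)(C)/C=C(\C)CC/C=C(/C)C=C
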